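The cyclopentenone (ring atoms C8–C12, prostanoid numbering) is disconnected at C9–C8, the bond from the ring carbonyl carbon to the ring carbon that bears the exocyclic 7Z alkene, and at C7–C6. The precursor is an acyclic 2-chloro-enal (formyl group cis to C12) whose silyl-protected carbinol carbon C12 carries a terminal alkyne. Zerovalent nickel joins the aldehyde carbon C9 to the internal alkyne carbon C8, which closes the five-membered ring, while the alkyne terminus C7 receives the C1–C6 alkenyl chain from an alkenylzirconium reagent on the same side as C9; this syn addition fixes the 7Z geometry. C12 comes from a Sharpless epoxidation; oxidation at C9 and acetylation finish the route.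

Key step: step 12

Remark: locants C1–C20 follow prostanoid numbering (C1 = ester carbon, ring = C8–C12, C9 = ketone, C10 = C–Cl, C12 = carbinol carbon); the target is read as 5E,7Z,14Z,12R.

Step 1
Reactants: 1 2-bromoprop-2-en-1-ol; 2 ethynyltri(propan-2-yl)silane
Product: 3 2-methylidene-4-[tri(propan-2-yl)silyl]but-3-yn-1-ol
Conditions: PdCl2(PPh3)2 (2 mol %), CuI (4 mol %), Et3N, THF, rt
Reagents that add atoms: none
Why: Sonogashira coupling of the vinyl bromide with the mono-protected acetylene should proceed under mild conditions and tolerate the free alcohol.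

Step 2
Reactants: 3 2-methylidene-4-[tri(propan-2-yl)silyl]but-3-yn-1-ol
Product: 4 [(2S)-2-{[tri(propan-2-yl)silyl]ethynyl}oxiran-2-yl]methanol
Conditions: Ti(OiPr)4 (10 mol %), L-(+)-diethyl tartrate (12 mol %), t-BuOOH, 4 Å molecular sieves, CH2Cl2, −20 °C
Reagents that add atoms: tert-butyl hydroperoxide, CC(C)(C)OO
Why: Sharpless asymmetric epoxidation; the L-(+)-tartrate catalyst should deliver oxygen to the face of the 2-substituted allylic alcohol that gives the (S)-epoxide (the sense known for 2-methylprop-2-en-1-ol), and this sets C12.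

Step 3
Reactants: 4 [(2S)-2-{[tri(propan-2-yl)silyl]ethynyl}oxiran-2-yl]methanol; 5 hept-1-yne
Product: 8 (2S)-2-{[tri(propan-2-yl)silyl]ethynyl}undec-4-yne-1,2-diol, via lithium hept-1-yn-1-ide 6 (not isolated), via diethyl(hept-1-yn-1-yl)aluminium 7 (not isolated)
Conditions: 5, n-BuLi, toluene, 0 °C; Et2AlCl; then 4, 0 °C → rt; aq. KNaC4H4O6 work-up
Reagents that add atoms: none
Why: hydroxyl-directed opening of a 2,3-epoxy alcohol by an alkynylalane should occur at the unsubstituted CH2 carbon remote from the carbinol, so the C12–O bond and its configuration are untouched.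

Step 4
Reactants: 8 (2S)-2-{[tri(propan-2-yl)silyl]ethynyl}undec-4-yne-1,2-diol
Product: 9 (2S,4Z)-2-{[tri(propan-2-yl)silyl]ethynyl}undec-4-ene-1,2-diol
Conditions: H2 (1 atm), Pd/CaCO3 poisoned with Pb(OAc)2 (Lindlar catalyst), quinoline, EtOAc, rt
Reagents that add atoms: none
Why: Lindlar semihydrogenation adds H2 syn to the dialkyl alkyne and should give the 14Z alkene, while the alkyne capped by the bulky silyl group is too hindered to be reduced.

Step 5
Reactants: 9 (2S,4Z)-2-{[tri(propan-2-yl)silyl]ethynyl}undec-4-ene-1,2-diol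
Product: 10 (2S,4Z)-2-ethynylundec-4-ene-1,2-diol
Conditions: n-Bu4NF, THF, 0 °C → rt
Reagents that add atoms: none
Why: fluoride-induced protodesilylation of the alkynylsilane should free the terminal alkyne without affecting the diol or the Z alkene.

Step 6
Reactants: 10 (2S,4Z)-2-ethynylundec-4-ene-1,2-diol
Product: 11 (2S,4Z)-2-ethynyl-1,2-bis[(triethylsilyl)oxy]undec-4-ene
Conditions: Et3SiOTf (2.5 equiv), 2,6-lutidine, CH2Cl2, −78 → 0 °C
Reagents that add atoms: triethylsilyl trifluoromethanesulfonate, CC[Si](CC)(CC)OS(=O)(=O)C(F)(F)F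
Why: silylation with a silyl triflate and a hindered pyridine base is strong enough to protect the tertiary propargylic alcohol as well as the primary one.

Step 7
Reactants: 11 (2S,4Z)-2-ethynyl-1,2-bis[(triethylsilyl)oxy]undec-4-ene
Product: 12 (2S,4Z)-2-ethynyl-2-[(triethylsilyl)oxy]undec-4-enal
Conditions: (COCl)2, DMSO, CH2Cl2, −78 → −30 °C; then Et3N, −78 → 0 °C
Reagents that add atoms: none
Why: Swern oxidation applied directly to a primary triethylsilyl ether should cleave and oxidize only the unhindered primary O–Si group and leave the tertiary silyl ether in place.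

Step 8
Reactants: 13 methyl 2-[bis(2,2,2-trifluoroethoxy)phosphoryl]acetate
Product: 14 methyl 2-[bis(2,2,2-trifluoroethoxy)phosphoryl]-2-chloroacetate
Conditions: SO2Cl2 (1.05 equiv), CH2Cl2, 0 °C → rt
Reagents that add atoms: sulfuryl chloride, O=S(=O)(Cl)Cl
Why: electrophilic α-chlorination of the doubly activated methylene group by sulfuryl chloride should give the monochloro phosphonate.

Step 9
Reactants: 12 (2S,4Z)-2-ethynyl-2-[(triethylsilyl)oxy]undec-4-enal; 14 methyl 2-[bis(2,2,2-trifluoroethoxy)phosphoryl]-2-chloroacetate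
Product: 15 methyl (2E,4R,6Z)-2-chloro-4-ethynyl-4-[(triethylsilyl)oxy]dodeca-2,6-dienoate
Conditions: KN(SiMe3)2, 18-crown-6, THF, −78 °C
Reagents that add atoms: none
Why: Still–Gennari olefination with the trifluoroethyl phosphonate and a dissociated potassium base should place the ester kinetically cis to the aldehyde-derived carbon (formally 2E because chlorine outranks the ester), and the aldehyde has no α-hydrogen, so C12 cannot epimerize.

Step 10
Reactants: 15 methyl (2E,4R,6Z)-2-chloro-4-ethynyl-4-[(triethylsilyl)oxy]dodeca-2,6-dienoate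
Product: 16 (2E,4R,6Z)-2-chloro-4-ethynyl-4-[(triethylsilyl)oxy]dodeca-2,6-dien-1-ol
Conditions: i-Bu2AlH (2.5 equiv), CH2Cl2, −78 °C; aq. KNaC4H4O6 work-up
Reagents that add atoms: none
Why: 1,2-reduction of the enoate by the aluminium hydride at low temperature should give the allylic alcohol and leave the vinyl chloride, the alkyne and the silyl ether untouched.

Step 11
Reactants: 16 (2E,4R,6Z)-2-chloro-4-ethynyl-4-[(triethylsilyl)oxy]dodeca-2,6-dien-1-ol
Product: 17 (2E,4R,6Z)-2-chloro-4-ethynyl-4-[(triethylsilyl)oxy]dodeca-2,6-dienal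
Conditions: Dess–Martin periodinane, pyridine, CH2Cl2, 0 °C
Reagents that add atoms: none
Why: Dess–Martin oxidation under buffered conditions should give the enal with the formyl group still cis to C12, since the quaternary γ-carbon rules out dienol formation as an isomerization path.

Step 12
Reactants: 17 (2E,4R,6Z)-2-chloro-4-ethynyl-4-[(triethylsilyl)oxy]dodeca-2,6-dienal; 18 methyl hex-5-ynoate
Product: 20 methyl (5E,7E)-7-{(5R)-3-chloro-2-hydroxy-5-[(2Z)-oct-2-en-1-yl]-5-[(triethylsilyl)oxy]cyclopent-3-en-1-ylidene}hept-5-enoate (both carbinol epimers; diene chain on the side of the carbinol carbon), via methyl (5E)-6-[chloridobis(cyclopentadienyl)zirconio]hex-5-enoate 19 (not isolated)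
Conditions: 18 (1.6 equiv), Cp2Zr(H)Cl (1.5 equiv), THF, rt; then 17, Ni(COD)2 (10 mol %), ZnCl2 (20 mol %), THF, 0 °C
Reagents that add atoms: none
Why: Zerovalent nickel binds the aldehyde and the alkyne of 17 and undergoes oxidative cyclization, which forms the C9–C8 bond and an oxanickelacyclopentene with nickel on C7; the alkenyl group of 19 is then transferred to nickel (assisted by ZnCl2) and reductive elimination forms C7–C6 with retention at both alkenyl carbons. The closest known reaction type is the nickel-catalysed alkylative cyclization of ynals with organozinc or alkenylzirconium reagents, a three-component aldehyde–alkyne–alkenylmetal coupling. The cyclopentene ring closes in a 5-exo-dig mode, the aldehyde carbon bonding to the internal alkyne carbon, and the cis C10=C11 double bond holds the two reacting groups within bonding distance. The only new stereocentre, the C9 carbinol, forms without control and is erased by the oxidation of step 13, whereas C12 is not touched. Because the metallacycle delivers C9 and C6 to the same side of the alkyne, the chain ends up cis to C9 (7Z once C9 is a ketone; formally 7E in the alcohol through a priority change) and the diene keeps the 5E geometry of 19. The step needs cyclization to outrun direct addition of 19 to the aldehyde and insertion of nickel into the C10–Cl bond; the pre-organized intramolecular pathway, phosphine-free Ni(COD)2 and 0 °C are relied on for this.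

Step 13
Reactants: 20 methyl (5E,7E)-7-{(5R)-3-chloro-2-hydroxy-5-[(2Z)-oct-2-en-1-yl]-5-[(triethylsilyl)oxy]cyclopent-3-en-1-ylidene}hept-5-enoate
Product: 21 methyl (5E,7Z)-7-{(5R)-3-chloro-5-[(2Z)-oct-2-en-1-yl]-2-oxo-5-[(triethylsilyl)oxy]cyclopent-3-en-1-ylidene}hept-5-enoate
Conditions: MnO2 (excess), CH2Cl2, rt
Reagents that add atoms: none
Why: MnO2 oxidation of the doubly allylic alcohol should give the cross-conjugated dienone under neutral conditions, converging both C9 epimers and preserving the 7Z geometry.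

Step 14
Reactants: 21 methyl (5E,7Z)-7-{(5R)-3-chloro-5-[(2Z)-oct-2-en-1-yl]-2-oxo-5-[(triethylsilyl)oxy]cyclopent-3-en-1-ylidene}hept-5-enoate
Product: 22 methyl (5E,7Z)-7-{(5R)-3-chloro-5-hydroxy-5-[(2Z)-oct-2-en-1-yl]-2-oxocyclopent-3-en-1-ylidene}hept-5-enoate
Conditions: HF·pyridine, pyridine, THF, 0 °C → rt
Reagents that add atoms: none
Why: buffered fluoride cleavage of the tertiary silyl ether should free the C12 alcohol without harming the methyl ester or the dienone.

Step 15
Reactants: 22 methyl (5E,7Z)-7-{(5R)-3-chloro-5-hydroxy-5-[(2Z)-oct-2-en-1-yl]-2-oxocyclopent-3-en-1-ylidene}hept-5-enoate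
Product: 23 methyl (5E,7Z)-7-{(5R)-5-acetoxy-3-chloro-5-[(2Z)-oct-2-en-1-yl]-2-oxocyclopent-3-en-1-ylidene}hept-5-enoate
Conditions: Ac2O, DMAP, Et3N, CH2Cl2, 0 °C → rt (short reaction time, exclusion of light)
Reagents that add atoms: acetic anhydride, CC(=O)OC(C)=O
Why: DMAP-catalysed acylation is strong enough to acetylate the tertiary alcohol; low temperature and short contact should limit nucleophile-induced isomerization of the exocyclic alkene.

Compound list
1 | 2-bromoprop-2-en-1-ol | OCC(Br)=C | starting material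
2 | ethynyltri(propan-2-yl)silane | C#C[Si](C(C)C)(C(C)C)C(C)C | starting material
3 | 2-methylidene-4-[tri(propan-2-yl)silyl]but-3-yn-1-ol | C=C(CO)C#C[Si](C(C)C)(C(C)C)C(C)C | intermediate
4 | [(2S)-2-{[tri(propan-2-yl)silyl]ethynyl}oxiran-2-yl]methanol | C1O[C@]1(CO)C#C[Si](C(C)C)(C(C)C)C(C)C | intermediate
5 | hept-1-yne | CCCCCC#C | starting material
6 | lithium hept-1-yn-1-ide | [Li]C#CCCCCC | intermediate (not isolated)
7 | diethyl(hept-1-yn-1-yl)aluminium | CC[Al](CC)C#CCCCCC | intermediate (not isolated)
8 | (2S)-2-{[tri(propan-2-yl)silyl]ethynyl}undec-4-yne-1,2-diol | CCCCCC#CC[C@@](C#C[Si](C(C)C)(C(C)C)C(C)C)(O)CO | intermediate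
9 | (2S,4Z)-2-{[tri(propan-2-yl)silyl]ethynyl}undec-4-ene-1,2-diol | CCCCC/C=C\C[C@@](C#C[Si](C(C)C)(C(C)C)C(C)C)(O)CO | intermediate
10 | (2S,4Z)-2-ethynylundec-4-ene-1,2-diol | CCCCC/C=C\C[C@@](C#C)(O)CO | intermediate
11 | (2S,4Z)-2-ethynyl-1,2-bis[(triethylsilyl)oxy]undec-4-ene | CCCCC/C=C\C[C@@](C#C)(O[Si](CC)(CC)CC)CO[Si](CC)(CC)CC | intermediate
12 | (2S,4Z)-2-ethynyl-2-[(triethylsilyl)oxy]undec-4-enal | CCCCC/C=C\C[C@@](C#C)(O[Si](CC)(CC)CC)C=O | intermediate
13 | methyl 2-[bis(2,2,2-trifluoroethoxy)phosphoryl]acetate | COC(=O)CP(=O)(OCC(F)(F)F)OCC(F)(F)F | starting material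
14 | methyl 2-[bis(2,2,2-trifluoroethoxy)phosphoryl]-2-chloroacetate | COC(=O)C(Cl)P(=O)(OCC(F)(F)F)OCC(F)(F)F | intermediate
15 | methyl (2E,4R,6Z)-2-chloro-4-ethynyl-4-[(triethylsilyl)oxy]dodeca-2,6-dienoate | CCCCC/C=C\C[C@@](C#C)(O[Si](CC)(CC)CC)/C=C(Cl)\C(=O)OC | intermediate
16 | (2E,4R,6Z)-2-chloro-4-ethynyl-4-[(triethylsilyl)oxy]dodeca-2,6-dien-1-ol | CCCCC/C=C\C[C@@](C#C)(O[Si](CC)(CC)CC)/C=C(Cl)\CO | intermediate
17 | (2E,4R,6Z)-2-chloro-4-ethynyl-4-[(triethylsilyl)oxy]dodeca-2,6-dienal | CCCCC/C=C\C[C@@](C#C)(O[Si](CC)(CC)CC)/C=C(Cl)\C=O | intermediate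
18 | methyl hex-5-ynoate | COC(=O)CCCC#C | starting material
19 | methyl (5E)-6-[chloridobis(cyclopentadienyl)zirconio]hex-5-enoate | COC(=O)CCC/C=C/[Zr](Cl)(C1C=CC=C1)C1C=CC=C1 | intermediate (not isolated)
20 | methyl (5E,7E)-7-{(5R)-3-chloro-2-hydroxy-5-[(2Z)-oct-2-en-1-yl]-5-[(triethylsilyl)oxy]cyclopent-3-en-1-ylidene}hept-5-enoate (both carbinol epimers) | CCCCC/C=C\C[C@@]1(O[Si](CC)(CC)CC)C=C(Cl)C(O)/C1=C\C=C\CCCC(=O)OC | intermediate
21 | methyl (5E,7Z)-7-{(5R)-3-chloro-5-[(2Z)-oct-2-en-1-yl]-2-oxo-5-[(triethylsilyl)oxy]cyclopent-3-en-1-ylidene}hept-5-enoate | CCCCC/C=C\C[C@@]1(O[Si](CC)(CC)CC)C=C(Cl)C(=O)/C1=C\C=C\CCCC(=O)OC | intermediate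
22 | methyl (5E,7Z)-7-{(5R)-3-chloro-5-hydroxy-5-[(2Z)-oct-2-en-1-yl]-2-oxocyclopent-3-en-1-ylidene}hept-5-enoate | CCCCC/C=C\C[C@@]1(O)C=C(Cl)C(=O)/C1=C\C=C\CCCC(=O)OC | intermediate
23 | methyl (5E,7Z)-7-{(5R)-5-acetoxy-3-chloro-5-[(2Z)-oct-2-en-1-yl]-2-oxocyclopent-3-en-1-ylidene}hept-5-enoate | CCCCC/C=C\C[C@@]1(OC(C)=O)C=C(Cl)C(=O)/C1=C\C=C\CCCC(=O)OC | target

Total step count: 15. Longest linear sequence: 14 steps (steps 1–7 and 9–15; step 8 prepares the olefination reagent).

Steps most likely to fail

1. Step 12. Zerovalent nickel may insert into the activated C10–Cl bond of the chloroenal, or the alkenylzirconium reagent may add directly to the aldehyde before ring closure, so that chemoselectivity is lost. The fallback sets out from 17 and comes back at 20, and replaces oxidative cyclization by a carbometalation–carbonyl addition cascade under monovalent rhodium. Alkyne 18 is hydroborated (pinacolborane, Cp2Zr(H)Cl cat., Et3N) to methyl (5E)-6-(4,4,5,5-tetramethyl-1,3,2-dioxaborolan-2-yl)hex-5-enoate F1. With [Rh(OH)(cod)]2 (3 mol %) in dioxane/H2O, the alkenylrhodium species from F1 should add syn across the terminal alkyne of 17, alkenyl group to C7 and rhodium to C8. The C8–rhodium bond then adds to the C9 aldehyde, which closes the same bond and gives 20 with the same alkene geometry. This is the known rhodium-catalysed cyclization of alkynals with organoboron reagents; it uses no low-valent nickel and no oxophilic organometallic.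

2. Step 9. Addition to the hindered α-quaternary aldehyde may be slow, and the kinetic cis selectivity may erode. The fallback sets out from 10 and comes back at 17, and lets a lactone ring enforce the geometry.
   - Diol 10 is oxidized at the primary alcohol only (TEMPO, PhI(OAc)2, CH2Cl2) to (2S,4Z)-2-ethynyl-2-hydroxyundec-4-enal F2.
   - Horner–Wadsworth–Emmons reaction of F2 with commercial triethyl 2-chloro-2-phosphonoacetate (NaH, THF) follows. The isomer with the ester cis to the free tertiary hydroxyl should lactonize spontaneously to (5R)-3-chloro-5-ethynyl-5-[(2Z)-oct-2-en-1-yl]furan-2(5H)-one F3, which is separated from the open-chain isomer.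
   - Me(MeO)NH·HCl/AlMe3 opens the lactone to (2E,4R,6Z)-2-chloro-4-ethynyl-4-hydroxy-N-methoxy-N-methyldodeca-2,6-dienamide F4.
   - Immediate silylation (Et3SiOTf, 2,6-lutidine) gives (2E,4R,6Z)-2-chloro-4-ethynyl-N-methoxy-N-methyl-4-[(triethylsilyl)oxy]dodeca-2,6-dienamide F5.
   - i-Bu2AlH at −78 °C reduces F5 directly to aldehyde 17.

3. Step 3. The Lewis-acidic alane may ionize the tertiary propargylic C–O bond, which would lead to attack at the quaternary carbon or rearrangement of the epoxide and so to loss of regiocontrol. The fallback sets out from 4 and comes back at 9, and uses a cuprate displacement at the CH2 terminus without a Lewis acid. n-C5H11MgBr and CuBr·SMe2 give bromomagnesium dipentylcuprate F6, which adds syn to acetylene to give bromomagnesium bis[(1Z)-hept-1-en-1-yl]cuprate F7. An excess of F7 (the free hydroxyl consumes part of it) should open epoxide 4 at the unsubstituted carbon and give the Z-alkenyl diol 9 directly, so that step 4 is no longer needed. The bulky silyl group on the alkyne terminus is relied on to suppress the competing conjugate (allene-forming) displacement.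

Further compounds
F1 | step 12 | methyl (5E)-6-(4,4,5,5-tetramethyl-1,3,2-dioxaborolan-2-yl)hex-5-enoate | COC(=O)CCC/C=C/B1OC(C)(C)C(C)(C)O1
F2 | step 9 | (2S,4Z)-2-ethynyl-2-hydroxyundec-4-enal | CCCCC/C=C\C[C@@](C#C)(O)C=O
F3 | step 9 | (5R)-3-chloro-5-ethynyl-5-[(2Z)-oct-2-en-1-yl]furan-2(5H)-one | CCCCC/C=C\C[C@@]1(C#C)OC(=O)C(Cl)=C1
F4 | step 9 | (2E,4R,6Z)-2-chloro-4-ethynyl-4-hydroxy-N-methoxy-N-methyldodeca-2,6-dienamide | CCCCC/C=C\C[C@@](C#C)(O)/C=C(Cl)\C(=O)N(C)OC
F5 | step 9 | (2E,4R,6Z)-2-chloro-4-ethynyl-N-methoxy-N-methyl-4-[(triethylsilyl)oxy]dodeca-2,6-dienamide | CCCCC/C=C\C[C@@](C#C)(O[Si](CC)(CC)CC)/C=C(Cl)\C(=O)N(C)OC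
F6 | step 3 | bromomagnesium dipentylcuprate | CCCCC[Cu-]CCCCC.[Mg+]Br
F7 | step 3 | bromomagnesium bis[(1Z)-hept-1-en-1-yl]cuprate | CCCCC/C=C\[Cu-]/C=C\CCCCC.[Mg+]Br
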